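The constants used here are assumed; what happens was integrated by code.

Before you repeat this run, decide to follow the capture agent rather than the clock, since its reading should tell you how the open intermediate divided.

starting material 0.013 M; reagent 1.00 equiv; capture agent 0.0130 M; free catalyst 2 mol%; second catalyst 2 mol%; time 10 h

    open intermediate + capture agent → trapped intermediate (k1 = 0.265 M⁻¹ s⁻¹)
    reagent + second catalyst + open intermediate → second catalyst + target (k2 = 2200 M⁻² s⁻¹)
    starting material + free catalyst → free catalyst + open intermediate (k3 = 12.3 M⁻¹ s⁻¹)

* which holds at 10 h: what has brought the reaction to rest, or that it has not come to rest (no working catalyst is left / it is still moving / the reagent has run out first / forward and back rates have come level / all of the starting material has reacted)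
* how much target there is at 10 h, in percent of the starting material charged
* how much trapped intermediate there is at 10 h, in percent of the starting material charged

- the reaction counts as stopped when no species that holds the starting material changes by six tenths of a point or more over the second half of the time
- run time (flask): 10 h

Take the settings one at a time, by hand. The free catalyst comes back in its own step, so [free catalyst] stays as charged and the starting material falls with a half-life of 0.0602 h. That makes the free catalyst a setting for speed. The capture step by itself, with the capture agent as charged, gives the open intermediate a half-life of 0.0559 h, so the time is a setting that should not matter, as 10 h is far longer than either half-life.

The second catalyst is another matter. Each open intermediate takes either one reagent or one capture agent, so write the two balances. The reagent falls at its constant times [second catalyst][open intermediate][reagent], and the capture agent at its constant times [open intermediate][capture agent]. Dividing one by the other removes [open intermediate] and time. What stays is S, the selectivity factor: the target step's constant times [second catalyst], divided by the capture step's constant. Here that is 2200 M⁻² s⁻¹ times 2.60 × 10⁻⁴ M over 0.265 M⁻¹ s⁻¹, so S = 2.16. More second catalyst raises S and so raises target.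

If r and c are the fractions of reagent and capture agent left, then r = c^S. A larger charge of capture agent leaves S alone but tilts the split toward the trapped intermediate. With equal charges, r and c add up to one once the open intermediate has drained, so target equals c. One Newton step from c = 0.7 gives 63.3% target, and I commit to that, with 36.7% trapped intermediate.

The forecast says all of the starting material has reacted, with 63% target and 37% trapped intermediate, and its ground is that “the reaction stopped because the starting material is exhausted”.

In this flask the outcome is that all of the starting material has reacted, with 63.0% target and 37.0% trapped intermediate at 10 h. At rest in this flask, the capture agent left, 63%, raised to S gives 36.9%, level with the 37% of reagent left, and with those amounts the target step's rate over the capture step's rate stands at 1.27, against S at the charge. In the neighbour with 0.022 M of capture agent, S is unchanged: its 71% of capture agent left, raised to S, gives 48.4%, level with its 48% of reagent left, and its target stands at 51.6%.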